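The target is the C15 ether of isocupressic acid with the 4α-oxygen of cryptomeridiol. Everything rests on cutting ring A of the eudesmane half at C10′–C1′ and C4′=C5′, which exposes ring B, whose C7′ already carries the three-carbon side chain, as (+)-dihydrocarvone. Its (R)-1-phenylethylamine imine, reacting through the tetrasubstituted secondary enamine, adds to ethyl vinyl ketone and, after hydrolysis, closes ring A by aldol condensation. One operation thus builds ring A and the quaternary C10′ methyl centre of (+)-α-cyperone. Later the 4α-oxygen is carried as a chloromethyl ether and joined to an alkenylalane made from a communic-acid-derived labdane alkyne.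

Key step: step 2

Assumption: commercial (+)-dihydrocarvone, usually sold mixed with its C2 epimer, is used as such because C2 is planarised in the reacting enamine; trans-communic acid, purchasable from natural-product suppliers, serves as the chiral-pool source of the labdane bicycle.

Step 1
Reactants: 1 (+)-dihydrocarvone + 2 (R)-1-phenylethylamine
Product: 3 N-[(R)-1-phenylethyl] imine of (+)-dihydrocarvone
Conditions: p-TsOH (cat.), toluene, reflux, Dean–Stark; used crude
Reagents that add atoms: none
Why: Acid-catalysed imine condensation driven by azeotropic removal of water; the C5 centre is untouched and the epimerisable C2 centre does not matter because it becomes sp2 in the next step.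

Step 2
Reactants: 3 N-[(R)-1-phenylethyl] imine of (+)-dihydrocarvone + 4 ethyl vinyl ketone
Product: 9 (+)-α-cyperone (eudesma-4,11-dien-3-one; 7β-isopropenyl; 10β-methyl), via secondary enamine 5 (not isolated), via Michael adduct imine 6 (not isolated), via 1,5-diketone 7 (not isolated), via aldol ketol 8 (not isolated)
Conditions: 4 (1.5 equiv), hydroquinone (trace), THF, 40 °C, 3–5 d; 10% aq AcOH, rt; crude, NaOMe, MeOH, rt → 50 °C
Reagents that add atoms: none
Why: Imine 3 equilibrates with its more substituted secondary enamine 5, which adds to s-cis ethyl vinyl ketone in a compact cyclic (aza-ene-like) transition state that forms C10′–C1′ while N–H passes to the enone α-carbon, giving imine 6; aqueous acetic acid then releases diketone 7 and the auxiliary, and methoxide closes ring A through ketol 8, which loses water to the C4′=C5′ enone. The closest known reaction type is the Michael addition of chiral 1-phenylethylamine imines of 2-alkylcyclohexanones to vinyl ketones, followed by a Robinson-type aldol condensation. Ring A closes by a 6-(enolendo)-exo-trig aldol addition of the C4′ enolate to the C5′ ring carbonyl, then E1cB dehydration. The new C10′ centre is set by the (R)-1-phenylethyl group: with its benzylic C–H in the enamine plane the phenyl ring blocks one face, so C1′ should be delivered to the α-face and the methyl group should end β, cis to the C7′ branch. Two selectivities are needed: alkylation at the methyl-bearing α-carbon, secured because the tetrasubstituted enamine is the tautomer that reacts by the internal proton-transfer path, and α-facial attack against the ring's own preference for axial attack syn to the C7′ group, secured by reagent control from the auxiliary. Because 1 is a single enantiomer, any C10′ epimer is a diastereomer and should be removable by chromatography.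

Step 3
Reactants: 9 (+)-α-cyperone
Product: 11 eudesma-3,11-dien-3-yl triflate (trans-fused; 5α-H), via lithium enolate 10 (not isolated)
Conditions: Li (2.2 equiv), t-BuOH (1.0 equiv), NH3(l)/THF, −78 → −33 °C; isoprene; NH3 removed; PhNTf2 (excess), THF, −78 → 0 °C
Reagents that add atoms: N-phenylbis(trifluoromethanesulfonimide), O=S(=O)(N(c1ccccc1)S(=O)(=O)C(F)(F)F)C(F)(F)F
Why: Dissolving-metal (Birch-type) reduction of the enone protonates C5′ axially, which should give the trans-fused Δ3 lithium enolate regiospecifically with H-5′ α (anti to the C10′ methyl), and O-sulfonylation traps it as the enol triflate (reductive enolate trapping).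

Step 4
Reactants: 11 eudesma-3,11-dien-3-yl triflate
Product: 12 11-hydroxyeudesm-3-en-3-yl triflate
Conditions: Co(acac)2 (20 mol%), PhSiH3 (2.5 equiv), O2 (1 atm), THF, rt; aq Na2S2O3
Reagents that add atoms: dioxygen, O=O
Why: Mukaiyama hydration (cobalt-hydride hydrogen-atom transfer, then O2 capture of the tertiary radical) should select the electron-rich 1,1-disubstituted isopropenyl group over the tetrasubstituted, electron-poor enol triflate; no stereocentre is formed.

Step 5
Reactants: 12 11-hydroxyeudesm-3-en-3-yl triflate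
Product: 13 11-(triethylsilyloxy)eudesm-3-en-3-yl triflate
Conditions: TESOTf (1.5 equiv), 2,6-lutidine, CH2Cl2, −78 → 0 °C
Reagents that add atoms: triethylsilyl trifluoromethanesulfonate, CC[Si](CC)(CC)OS(=O)(=O)C(F)(F)F
Why: Silyl-triflate silylation of a tertiary alcohol with a hindered pyridine base; the enol triflate is inert, and the ether marks C11′–OH so that only the later C4′–OH is free.

Step 6
Reactants: 13 11-(triethylsilyloxy)eudesm-3-en-3-yl triflate
Product: 14 α-eudesmol triethylsilyl ether (11-triethylsilyloxy-eudesm-3-ene)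
Conditions: Pd(OAc)2 (5 mol%), PPh3 (10 mol%), HCO2H, n-Bu3N, DMF, 60 °C
Reagents that add atoms: none
Why: Palladium-catalysed formate reduction of an enol triflate (oxidative addition, formate decarboxylation, reductive elimination) replaces C3′–OTf by C3′–H without moving the double bond.

Step 7
Reactants: 14 α-eudesmol triethylsilyl ether
Product: 15 3α,4α-epoxy-11-(triethylsilyloxy)eudesmane
Conditions: mCPBA (1.1 equiv), NaHCO3, CH2Cl2, 0 °C
Reagents that add atoms: m-chloroperoxybenzoic acid, OOC(=O)c1cccc(Cl)c1
Why: Prilezhaev epoxidation of the trisubstituted olefin should occur on the α-face because the axial C10′ methyl group shields the β-face, which sets C3′ and the 4α-oxygen at C4′.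

Step 8
Reactants: 15 3α,4α-epoxy-11-(triethylsilyloxy)eudesmane
Product: 16 cryptomeridiol 11-triethylsilyl ether (eudesmane-4α,11-diol 11-TES ether)
Conditions: LiAlH4, THF, reflux; aq NaOH work-up
Reagents that add atoms: none
Why: SN2 hydride opening of the trisubstituted epoxide at the less substituted C3′ leaves the C4′–O bond untouched, so the tertiary 4α-alcohol with 4β-methyl should result with retention at C4′.

Step 9
Reactants: 16 cryptomeridiol 11-triethylsilyl ether
Product: 17 4-O-(methylthiomethyl)-11-O-(triethylsilyl)cryptomeridiol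
Conditions: DMSO, Ac2O, AcOH, rt, 48 h
Reagents that add atoms: dimethyl sulfoxide, CS(C)=O
Why: Pummerer-type methylthiomethylation with DMSO/Ac2O is a standard way to etherify tertiary alcohols, which cannot be oxidised under these conditions.

Step 10
Reactants: 17 4-O-(methylthiomethyl)-11-O-(triethylsilyl)cryptomeridiol
Product: 18 4-O-(chloromethyl)-11-O-(triethylsilyl)cryptomeridiol
Conditions: SO2Cl2 (1.05 equiv), CH2Cl2, −78 → 0 °C; volatiles removed in vacuo; used at once
Reagents that add atoms: sulfuryl chloride, ClS(Cl)(=O)=O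
Why: Chlorinolysis of the O,S-acetal with sulfuryl chloride converts methylthiomethyl ethers, including tert-alkyl ones, into chloromethyl ethers under aprotic conditions that should spare the silyl ether.

Step 11
Reactants: 19 trans-communic acid (labda-8(17),12E,14-trien-19-oic acid)
Product: 20 2-(trimethylsilyl)ethyl trans-communate
Conditions: Me3SiCH2CH2OH (1.5 equiv), PPh3, DIAD, THF, 0 °C → rt
Reagents that add atoms: 2-(trimethylsilyl)ethanol, C[Si](C)(C)CCO
Why: Mitsunobu esterification alkylates the carboxylate oxygen with the activated primary alcohol, so the steric hindrance of the axial C19 acid should not matter.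

Step 12
Reactants: 20 2-(trimethylsilyl)ethyl trans-communate
Product: 23 2-(trimethylsilyl)ethyl 12-hydroxy-13,14,15,16-tetranorlabd-8(17)-en-19-oate, via 12,13-ozonide 21 (not isolated), via C12 aldehyde 22 (not isolated)
Conditions: O3 (1 equiv, Sudan Red 7B end point), CH2Cl2, −78 °C; Me2S, −78 °C → rt; MeOH, NaBH4, 0 °C
Reagents that add atoms: ozone, [O-][O+]=O
Why: Ozonolysis with one equivalent of ozone should cleave the most electron-rich, trisubstituted C12=C13 bond in preference to the vinyl and exocyclic 1,1-disubstituted olefins, and reductive work-up followed by borohydride reduction gives the C12 alcohol.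

Step 13
Reactants: 23 2-(trimethylsilyl)ethyl 12-hydroxy-13,14,15,16-tetranorlabd-8(17)-en-19-oate
Product: 24 2-(trimethylsilyl)ethyl 12-iodo-13,14,15,16-tetranorlabd-8(17)-en-19-oate
Conditions: I2, PPh3, imidazole, CH2Cl2, 0 °C → rt
Reagents that add atoms: iodine, II
Why: Appel-type iodination converts the unhindered primary alcohol into the iodide by SN2 displacement of the oxyphosphonium group.

Step 14
Reactants: 24 2-(trimethylsilyl)ethyl 12-iodo-13,14,15,16-tetranorlabd-8(17)-en-19-oate
Product: 25 2-(trimethylsilyl)ethyl 15,16-dinorlabd-8(17)-en-13-yn-19-oate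
Conditions: LiC≡CH·H2NCH2CH2NH2 (3 equiv), DMSO, rt
Reagents that add atoms: lithium acetylide–ethylenediamine complex, [Li]C#C.NCCN
Why: SN2 alkylation of lithium acetylide by an unbranched primary iodide in DMSO installs C13≡C14; the hindered, non-enolisable C19 ester should not be attacked.

Step 15
Reactants: 25 2-(trimethylsilyl)ethyl 15,16-dinorlabd-8(17)-en-13-yn-19-oate + 18 4-O-(chloromethyl)-11-O-(triethylsilyl)cryptomeridiol
Product: 27 2-(trimethylsilyl)ethyl ester 11′-triethylsilyl ether of the target, via alkenylalane 26 (not isolated)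
Conditions: 25, Me3Al (2.5 equiv), Cp2ZrCl2 (0.3 equiv), CH2Cl2, rt, 16 h; excess Me3Al removed in vacuo; 18 (0.8 equiv), CH2Cl2, −20 → 0 °C
Reagents that add atoms: trimethylaluminium, C[Al](C)C
Why: Zirconium-catalysed carboalumination (Negishi carboalumination) adds methyl and aluminium syn across the terminal alkyne with methyl at C13, which fixes the 13E geometry, and the alkenylalane then substitutes the α-chloro ether with retention of olefin geometry, so that C14–C15 is formed and no substitution at the hindered tertiary oxygen is needed.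

Step 16
Reactants: 27 2-(trimethylsilyl)ethyl ester 11′-triethylsilyl ether of the target
Product: 28 CNP0156875.1 (15-O-(cryptomeridiol-4-yl) isocupressic acid)
Conditions: TBAF (6 equiv), THF, rt → 45 °C; aq NH4Cl
Reagents that add atoms: none
Why: Fluoride-induced desilylation should cleave the triethylsilyl ether and, by β-elimination of the 2-(trimethylsilyl)ethyl group, the ester, without touching any stereocentre, the allylic ether or the olefins.

Compound list
1 | (+)-dihydrocarvone, (2R,5R)-2-methyl-5-(prop-1-en-2-yl)cyclohexanone | C[C@@H]1CC[C@@H](C(C)=C)CC1=O | starting material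
2 | (R)-1-phenylethylamine | C[C@@H](N)c1ccccc1 | starting material
3 | N-[(R)-1-phenylethyl] imine of (+)-dihydrocarvone (C=N geometry labile) | C[C@@H]1CC[C@@H](C(C)=C)CC1=N[C@H](C)c1ccccc1 | intermediate
4 | ethyl vinyl ketone (pent-1-en-3-one) | CCC(=O)C=C | starting material
5 | secondary enamine, (5R)-2-methyl-N-[(R)-1-phenylethyl]-5-(prop-1-en-2-yl)cyclohex-1-en-1-amine | CC1=C(N[C@H](C)c2ccccc2)C[C@H](C(C)=C)CC1 | intermediate
6 | N-[(R)-1-phenylethyl] imine of (2S,5R)-2-methyl-2-(3-oxopentyl)-5-(prop-1-en-2-yl)cyclohexanone | CCC(=O)CC[C@]1(C)CC[C@@H](C(C)=C)CC1=N[C@H](C)c1ccccc1 | intermediate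
7 | (2S,5R)-2-methyl-2-(3-oxopentyl)-5-(prop-1-en-2-yl)cyclohexanone | CCC(=O)CC[C@]1(C)CC[C@@H](C(C)=C)CC1=O | intermediate
8 | 5-hydroxyeudesm-11-en-3-one (aldol ketol; C4′ and C5′ not defined, both dehydrate to 9) | CC1C(=O)CC[C@]2(C)CC[C@@H](C(C)=C)CC12O | intermediate
9 | (+)-α-cyperone, (4aS,7R)-1,4a-dimethyl-7-(prop-1-en-2-yl)-4,4a,5,6,7,8-hexahydronaphthalen-2(3H)-one | CC1=C2C[C@H](C(C)=C)CC[C@@]2(C)CCC1=O | intermediate
10 | lithium eudesma-3,11-dien-3-olate (5α-H, 10β-CH3, 7β-isopropenyl) | CC1=C(O[Li])CC[C@]2(C)CC[C@@H](C(C)=C)C[C@@H]12 | intermediate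
11 | eudesma-3,11-dien-3-yl triflate (trans-fused, 5α-H, 10β-CH3, 7β-isopropenyl) | CC1=C(OS(=O)(=O)C(F)(F)F)CC[C@]2(C)CC[C@@H](C(C)=C)C[C@@H]12 | intermediate
12 | 11-hydroxyeudesm-3-en-3-yl triflate | CC1=C(OS(=O)(=O)C(F)(F)F)CC[C@]2(C)CC[C@@H](C(C)(C)O)C[C@@H]12 | intermediate
13 | 11-(triethylsilyloxy)eudesm-3-en-3-yl triflate | CC1=C(OS(=O)(=O)C(F)(F)F)CC[C@]2(C)CC[C@@H](C(C)(C)O[Si](CC)(CC)CC)C[C@@H]12 | intermediate
14 | α-eudesmol triethylsilyl ether (eudesm-3-ene, 5α-H, 10β-CH3, 7β-CMe2OTES) | CC1=CCC[C@]2(C)CC[C@@H](C(C)(C)O[Si](CC)(CC)CC)C[C@@H]12 | intermediate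
15 | 3α,4α-epoxy-11-(triethylsilyloxy)eudesmane (4β-CH3) | C[C@@]12O[C@@H]1CC[C@]3(C)CC[C@@H](C(C)(C)O[Si](CC)(CC)CC)C[C@@H]23 | intermediate
16 | cryptomeridiol 11-triethylsilyl ether (4α-OH, 4β-CH3, 5α-H, 10β-CH3, 7β-CMe2OTES) | O[C@]1(C)CCC[C@]2(C)CC[C@@H](C(C)(C)O[Si](CC)(CC)CC)C[C@H]21 | intermediate
17 | 4-O-(methylthiomethyl)-11-O-(triethylsilyl)cryptomeridiol | CSCO[C@]1(C)CCC[C@]2(C)CC[C@@H](C(C)(C)O[Si](CC)(CC)CC)C[C@H]21 | intermediate
18 | 4-O-(chloromethyl)-11-O-(triethylsilyl)cryptomeridiol | ClCO[C@]1(C)CCC[C@]2(C)CC[C@@H](C(C)(C)O[Si](CC)(CC)CC)C[C@H]21 | intermediate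
19 | trans-communic acid, (4S,5R,9S,10R)-labda-8(17),12E,14-trien-19-oic acid | C=C1CC[C@@H]2[C@](C)(CCC[C@]2(C)C(=O)O)[C@H]1C/C=C(C)/C=C | starting material
20 | 2-(trimethylsilyl)ethyl trans-communate | C=C1CC[C@@H]2[C@](C)(CCC[C@]2(C)C(=O)OCC[Si](C)(C)C)[C@H]1C/C=C(C)/C=C | intermediate
21 | 12,13-ozonide of 20 (1,2,4-trioxolane; mixture at the two trioxolane carbons) | C=C1CC[C@@H]2[C@](C)(CCC[C@]2(C)C(=O)OCC[Si](C)(C)C)[C@H]1CC1OOC(C)(C=C)O1 | intermediate
22 | 2-(trimethylsilyl)ethyl 12-oxo-13,14,15,16-tetranorlabd-8(17)-en-19-oate | C=C1CC[C@@H]2[C@](C)(CCC[C@]2(C)C(=O)OCC[Si](C)(C)C)[C@H]1CC=O | intermediate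
23 | 2-(trimethylsilyl)ethyl 12-hydroxy-13,14,15,16-tetranorlabd-8(17)-en-19-oate | C=C1CC[C@@H]2[C@](C)(CCC[C@]2(C)C(=O)OCC[Si](C)(C)C)[C@H]1CCO | intermediate
24 | 2-(trimethylsilyl)ethyl 12-iodo-13,14,15,16-tetranorlabd-8(17)-en-19-oate | C=C1CC[C@@H]2[C@](C)(CCC[C@]2(C)C(=O)OCC[Si](C)(C)C)[C@H]1CCI | intermediate
25 | 2-(trimethylsilyl)ethyl 15,16-dinorlabd-8(17)-en-13-yn-19-oate | C=C1CC[C@@H]2[C@](C)(CCC[C@]2(C)C(=O)OCC[Si](C)(C)C)[C@H]1CCC#C | intermediate
26 | (13E)-14-(dimethylalumino)-15-norlabda-8(17),13-dien-19-oic acid 2-(trimethylsilyl)ethyl ester | C=C1CC[C@@H]2[C@](C)(CCC[C@]2(C)C(=O)OCC[Si](C)(C)C)[C@H]1CC/C(C)=C/[Al](C)C | intermediate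
27 | 2-(trimethylsilyl)ethyl ester, 11′-triethylsilyl ether of the target | C=C1CC[C@@H]2[C@](C)(CCC[C@]2(C)C(=O)OCC[Si](C)(C)C)[C@H]1CC/C(C)=C/CO[C@]1(C)CCC[C@]2(C)CC[C@@H](C(C)(C)O[Si](CC)(CC)CC)C[C@H]21 | intermediate
28 | CNP0156875.1, 15-O-(cryptomeridiol-4-yl) isocupressic acid | C=C1CC[C@@H]2[C@](C)(CCC[C@]2(C)C(=O)O)[C@H]1CC/C(C)=C/CO[C@]1(C)CCC[C@]2(C)CC[C@@H](C(C)(C)O)C[C@H]21 | target

Total step count: 16. Longest linear sequence: 12 steps (steps 1–10, 15, 16); the labdane branch is steps 11–14.

Steps most likely to fail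

Step 2. The facial selectivity at C10′ may be eroded because the auxiliary has to override the ring's own bias, and the slow addition may be outrun by polymerisation of the enone. The fallback sets out from 1 and comes back at 9, and replaces auxiliary control by substrate control. Hydrogen chloride is added to the isopropenyl group of 1 (HCl, AcOH, 0 °C) to give dihydrocarvone hydrochloride F1. KOH in MeOH closes the cyclopropane by intramolecular enolate alkylation to give (−)-2-carone F2. Base-mediated Robinson annulation of F2 with 4 (KOH, EtOH) can only alkylate the methyl-bearing α-carbon and should do so anti to the fused dimethylcyclopropane, which would give 6,11-cycloeudesm-4-en-3-one F3 with the required C10′ configuration. HCl in AcOH opens the cyclopropane by homoconjugate addition to 11-chloroeudesm-4-en-3-one F4. Dehydrochlorination (NaOAc, AcOH, heat) then leads to 9, with the isopropylidene isomer to be removed by chromatography.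

Step 15. The aluminium Lewis acids may ionise the tert-alkyl chloromethyl ether (loss of formaldehyde, elimination at C4′), or methyl transfer may compete with alkenyl transfer. The fallback sets out from 25 and 16 and comes back at 27. The same carboalumination of 25 is followed by n-BuLi (alanate formation) and paraformaldehyde to give 2-(trimethylsilyl)ethyl isocupressate F5. CBr4/PPh3 (CH2Cl2, 0 °C) converts it into 2-(trimethylsilyl)ethyl 15-bromo-labda-8(17),13E-dien-19-oate F6. The potassium alkoxide of 16 (KH, 18-crown-6, THF, 0 °C) is then alkylated with F6 in a Williamson etherification to give 27.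

Step 12. Chemoselectivity may be lost if ozone also attacks the vinyl and exocyclic olefins before the C12=C13 bond is consumed. The fallback sets out from 20 and comes back at 23, and removes the need for selectivity. Exhaustive ozonolysis (excess O3, CH2Cl2/MeOH, −78 °C; Me2S) cleaves all three olefins to give 2-(trimethylsilyl)ethyl 8,12-dioxo-13,14,15,16,17-pentanorlabdan-19-oate F7. NaBH4 (1 equiv, EtOH, −40 °C) reduces only the aldehyde to give 2-(trimethylsilyl)ethyl 12-hydroxy-8-oxo-13,14,15,16,17-pentanorlabdan-19-oate F8, which may sit partly as its cyclic hemiketal. Wittig methylenation (Ph3P=CH2 in excess, THF, reflux) restores C8=C17 and gives 23.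

Further compounds
F1 | step 2 | dihydrocarvone hydrochloride, (2R,5R)-5-(2-chloropropan-2-yl)-2-methylcyclohexanone | C[C@@H]1CC[C@@H](C(C)(C)Cl)CC1=O
F2 | step 2 | (−)-2-carone, 3,7,7-trimethylbicyclo[4.1.0]heptan-2-one (cyclopropane on the face of the former isopropenyl group) | C[C@@H]1CC[C@H]2C(C)(C)[C@H]2C1=O
F3 | step 2 | 6,11-cycloeudesm-4-en-3-one (10β-CH3, cyclopropane on the β-face) | CC1=C2[C@H]3[C@@H](CC[C@@]2(C)CCC1=O)C3(C)C
F4 | step 2 | 11-chloroeudesm-4-en-3-one | CC1=C2C[C@H](C(C)(C)Cl)CC[C@@]2(C)CCC1=O
F5 | step 15 | 2-(trimethylsilyl)ethyl isocupressate | C=C1CC[C@@H]2[C@](C)(CCC[C@]2(C)C(=O)OCC[Si](C)(C)C)[C@H]1CC/C(C)=C/CO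
F6 | step 15 | 2-(trimethylsilyl)ethyl 15-bromo-labda-8(17),13E-dien-19-oate | C=C1CC[C@@H]2[C@](C)(CCC[C@]2(C)C(=O)OCC[Si](C)(C)C)[C@H]1CC/C(C)=C/CBr
F7 | step 12 | 2-(trimethylsilyl)ethyl 8,12-dioxo-13,14,15,16,17-pentanorlabdan-19-oate | O=C1CC[C@@H]2[C@](C)(CCC[C@]2(C)C(=O)OCC[Si](C)(C)C)[C@H]1CC=O
F8 | step 12 | 2-(trimethylsilyl)ethyl 12-hydroxy-8-oxo-13,14,15,16,17-pentanorlabdan-19-oate | O=C1CC[C@@H]2[C@](C)(CCC[C@]2(C)C(=O)OCC[Si](C)(C)C)[C@H]1CCO
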